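Atoms carry lignan labels: the aryl-bearing O–CH carbons are C7 and C7', the ring-fusion CH is C8, the ring-fusion carbinol is C8', the O–CH2 carbons are C9 and C9'. Everything rests on cutting ring A (C7–O–C9'–C8'–C8), a 3-hydroxyoxolane, into two pieces: ethyl bromopyruvate supplies C8'(OH), C9'H2 and C7', a vanilloylacetate supplies C7 with its aryl group, C8, C9 and the ring oxygen. One amine-catalysed asymmetric interrupted Feist–Benary annulation forges C8–C8' and O–C9', closes ring A as a hydroxydihydrofuran and sets C8', the centre that later relays C7, C8 and C7'. The precursor is the silyl-protected ethyl aroylacetate; the product's two unlike esters then build ring B (C7'–O–C9–C8–C8').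

Key step: step 3

Remark on the target: as drawn it is the (7R,8R,7'S,8'S) isomer, (3S,3aS,6R,6aR) in furo[3,4-c]furan numbering. Rings A and B are cis-fused, H7, H8, H7' and the C8' hydroxyl lie on the convex face, and both aryl groups are endo.

Assumption: the quinidine-derived bis-cinchona catalyst is taken to give the (S)-carbinol 7 with this aroylacetate. If the sense of induction is the reverse, the quinine-derived pseudoenantiomer (DHQ)2PYR is used in the same step and nothing else changes.

Step 1
Reactants: 1 acetovanillone; 2 diethyl carbonate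
Product: 3 ethyl 3-(4-hydroxy-3-methoxyphenyl)-3-oxopropanoate
Conditions: NaH (3.5 equiv), 2 (5 equiv), THF, reflux; then AcOH, H2O, 0 °C
Reagents that add atoms: none
Why: Claisen-type C-ethoxycarbonylation of the methyl ketone enolate, in which excess hydride holds the phenol as its phenoxide and the product as its stabilised enolate, so the equilibrium is pulled forward and any carbonate formed on the phenol oxygen is returned by ethoxide.

Step 2
Reactants: 3 ethyl 3-(4-hydroxy-3-methoxyphenyl)-3-oxopropanoate
Product: 4 ethyl 3-[4-(tert-butyldimethylsilyloxy)-3-methoxyphenyl]-3-oxopropanoate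
Conditions: TBSCl (1.1 equiv), imidazole (2.2 equiv), CH2Cl2, 0 °C → rt
Reagents that add atoms: tert-butyldimethylsilyl chloride, CC(C)(C)[Si](C)(C)Cl
Why: Silyl ether formation is selective for the acidic phenol because a β-ketoester is not O-silylated by TBSCl/imidazole, and placing this step after the Claisen condensation keeps the silyl ether away from ethoxide.

Step 3
Reactants: 4 ethyl 3-[4-(tert-butyldimethylsilyloxy)-3-methoxyphenyl]-3-oxopropanoate; 5 ethyl bromopyruvate
Product: 7 diethyl (4S)-2-[4-(tert-butyldimethylsilyloxy)-3-methoxyphenyl]-4-hydroxy-4,5-dihydrofuran-3,4-dicarboxylate, via acyclic bromohydrin aldol adduct 6 (not isolated)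
Conditions: (DHQD)2PYR (hydroquinidine 2,5-diphenylpyrimidine-4,6-diyl diether, 10 mol%), 1,8-bis(dimethylamino)naphthalene (1.05 equiv), THF, −78 °C → −20 °C; pH 7 buffer work-up
Reagents that add atoms: none
Why: The quinuclidine nitrogen of the catalyst, backed by 1,8-bis(dimethylamino)naphthalene as proton sink, deprotonates 4 at C8 and the chiral ammonium enolate adds through C8 to the very electrophilic ketone of 5 (aldol step, C8–C8' bond) to give bromohydrin 6, whose aroyl enol oxygen then displaces bromide at C9' (O–C9' bond). The closest known reaction type is the cinchona-alkaloid-catalysed enantioselective interrupted Feist–Benary reaction of 1,3-dicarbonyl compounds with bromopyruvates. Ring A closes by 5-exo-tet O-alkylation, which is irreversible and so locks in the aldol selectivity before retro-aldol can erode it. C8', the only new stereocentre, is set by catalyst control of the enantiofacial addition to the pyruvate ketone inside the ion pair, whereas C8 is stereogenic only in 6 and becomes sp2 in 7. The step needs aldol addition to win over direct SN2 alkylation at the CH2Br carbon and over epoxide closure, which the high electrophilicity of the α-keto ester and the amine (not alkoxide) base secure, and it needs ring closure through the ketone oxygen and not the ester oxygen, which the more nucleophilic aroyl enol oxygen secures. Low temperature and the absence of acid stop the sequence at the hydroxydihydrofuran instead of the furan.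

Step 4
Reactants: 7 diethyl (4S)-2-[4-(tert-butyldimethylsilyloxy)-3-methoxyphenyl]-4-hydroxy-4,5-dihydrofuran-3,4-dicarboxylate
Product: 8 ethyl (4S)-2-[4-(tert-butyldimethylsilyloxy)-3-methoxyphenyl]-4-hydroxy-4-[methoxy(methyl)carbamoyl]-4,5-dihydrofuran-3-carboxylate
Conditions: MeNH(OMe)·HCl (3 equiv), i-PrMgCl (7 equiv), THF, −20 °C → 0 °C; aq. NH4Cl
Reagents that add atoms: N,O-dimethylhydroxylamine hydrochloride, CNOC.Cl
Why: Weinreb amidation of an ester by the chloromagnesium amide is directed to C7' because the α-hydroxy ester is far more electrophilic than the C9 ester, a push–pull vinylogous carbonate on a tetrasubstituted alkene, and the basic, acid-free medium cannot dehydrate the carbinol or touch C8'.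

Step 5
Reactants: 9 4-bromo-2-methoxyphenol
Product: 10 (4-bromo-2-methoxyphenoxy)(tert-butyl)dimethylsilane
Conditions: TBSCl (1.1 equiv), imidazole (2.2 equiv), DMF, rt
Reagents that add atoms: tert-butyldimethylsilyl chloride, CC(C)(C)[Si](C)(C)Cl
Why: Routine silyl ether formation on a phenol, which masks the acidic proton before bromine–lithium exchange and puts the same protecting group on both aryl rings.

Step 6
Reactants: 8 ethyl (4S)-2-[4-(tert-butyldimethylsilyloxy)-3-methoxyphenyl]-4-hydroxy-4-[methoxy(methyl)carbamoyl]-4,5-dihydrofuran-3-carboxylate; 10 (4-bromo-2-methoxyphenoxy)(tert-butyl)dimethylsilane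
Product: 12 ethyl (4S)-4-[4-(tert-butyldimethylsilyloxy)-3-methoxybenzoyl]-2-[4-(tert-butyldimethylsilyloxy)-3-methoxyphenyl]-4-hydroxy-4,5-dihydrofuran-3-carboxylate, via aryllithium 11 (not isolated)
Conditions: 10 (2.6 equiv), n-BuLi (2.5 equiv), THF, −78 °C; then 8, THF, −78 °C; aq. NH4Cl
Reagents that add atoms: none
Why: Bromine–lithium exchange followed by the Weinreb ketone synthesis should stop at the ketone because the chelated tetrahedral intermediate survives until the quench, one equivalent of 11 being spent on the tertiary hydroxyl, while the deactivated C9 ester is left alone at −78 °C and C8, still sp2, cannot epimerise.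

Step 7
Reactants: 12 ethyl (4S)-4-[4-(tert-butyldimethylsilyloxy)-3-methoxybenzoyl]-2-[4-(tert-butyldimethylsilyloxy)-3-methoxyphenyl]-4-hydroxy-4,5-dihydrofuran-3-carboxylate
Product: 13 ethyl (2R,3R,4S)-4-[4-(tert-butyldimethylsilyloxy)-3-methoxybenzoyl]-2-[4-(tert-butyldimethylsilyloxy)-3-methoxyphenyl]-4-hydroxyoxolane-3-carboxylate
Conditions: H2 (50 bar), [Ir(cod)(PCy3)(py)]PF6 (10 mol%), CH2Cl2, rt
Reagents that add atoms: none
Why: In this hydroxyl-directed homogeneous hydrogenation the C8' hydroxyl binds the cationic iridium centre and both hydrogens are delivered syn to C7 and C8 from the hydroxyl face, which is also the open face opposite the bulky aroyl group, so H7, H8 and OH should end up cis with aryl, ester and aroyl groups together on the other face, and this catalyst spares the aryl ketone and the new benzylic C–O bond.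

Step 8
Reactants: 13 ethyl (2R,3R,4S)-4-[4-(tert-butyldimethylsilyloxy)-3-methoxybenzoyl]-2-[4-(tert-butyldimethylsilyloxy)-3-methoxyphenyl]-4-hydroxyoxolane-3-carboxylate
Product: 14 (3S,4R,5R)-5-[4-(tert-butyldimethylsilyloxy)-3-methoxyphenyl]-3-{[4-(tert-butyldimethylsilyloxy)-3-methoxyphenyl](hydroxy)methyl}-4-(hydroxymethyl)oxolan-3-ol (both C7' epimers)
Conditions: LiBH4 (4 equiv), THF, 0 °C → rt; aq. NH4Cl
Reagents that add atoms: none
Why: Borohydride reduction of the ketone and the ester is mild enough for the aryl silyl ethers and for the enolisable C8 centre, and the C7' carbinol may form as either epimer because step 9 returns it to the ketone level.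

Step 9
Reactants: 14 (3S,4R,5R)-5-[4-(tert-butyldimethylsilyloxy)-3-methoxyphenyl]-3-{[4-(tert-butyldimethylsilyloxy)-3-methoxyphenyl](hydroxy)methyl}-4-(hydroxymethyl)oxolan-3-ol (both C7' epimers)
Product: 16 (3aS,6R,6aR)-3,6-bis[4-(tert-butyldimethylsilyloxy)-3-methoxyphenyl]tetrahydro-1H,3H-furo[3,4-c]furan-3,3a(4H)-diol (ring B hemiketal; anomeric centre C7' not defined), via open-chain hydroxy ketone 15 (not isolated)
Conditions: activated MnO2 (15 equiv), CH2Cl2, rt
Reagents that add atoms: none
Why: Activated MnO2 oxidises only the secondary benzylic C7' alcohol and leaves the primary and tertiary hydroxyls, and ketone 15 should be captured at once by the cis-placed C9 hydroxyl as the five-membered hemiketal of ring B, which has no carbinol hydrogen and so resists further oxidation.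

Step 10
Reactants: 16 (3aS,6R,6aR)-3,6-bis[4-(tert-butyldimethylsilyloxy)-3-methoxyphenyl]tetrahydro-1H,3H-furo[3,4-c]furan-3,3a(4H)-diol
Product: 18 (3S,3aS,6R,6aR)-3,6-bis[4-(tert-butyldimethylsilyloxy)-3-methoxyphenyl]tetrahydro-1H,3H-furo[3,4-c]furan-3a(4H)-ol, via ring B oxocarbenium ion 17 (not isolated)
Conditions: Et3SiH (5 equiv), BF3·OEt2 (2 equiv), CH2Cl2, −78 °C → −40 °C; aq. NaHCO3
Reagents that add atoms: none
Why: In this ionic hydrogenation of a hemiketal, BF3·OEt2 ionises 16 to the aryl-stabilised oxocarbenium ion 17 and the silane delivers hydride to C7' from the convex face of the cis-fused bicycle, the concave face being shielded by ring A and its endo aryl group, so H7' should come out cis to the C8' hydroxyl with the aryl group endo, while the low temperature keeps the C7 benzylic ether from ionising.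

Step 11
Reactants: 18 (3S,3aS,6R,6aR)-3,6-bis[4-(tert-butyldimethylsilyloxy)-3-methoxyphenyl]tetrahydro-1H,3H-furo[3,4-c]furan-3a(4H)-ol
Product: 19 (3S,3aS,6R,6aR)-3,6-bis(4-hydroxy-3-methoxyphenyl)tetrahydro-1H,3H-furo[3,4-c]furan-3a(4H)-ol (CNP0138682.2)
Conditions: TBAF (2.4 equiv), AcOH (2.4 equiv), THF, 0 °C
Reagents that add atoms: none
Why: Fluoride cleaves both aryl silyl ethers, and buffering with acetic acid at 0 °C should keep the freed p-hydroxybenzyl ethers from opening through quinone methides, so the endo aryl groups are not epimerised.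

Compound list
1 | acetovanillone, 1-(4-hydroxy-3-methoxyphenyl)ethanone | CC(=O)c1ccc(O)c(OC)c1 | starting material
2 | diethyl carbonate | CCOC(=O)OCC | starting material
3 | ethyl 3-(4-hydroxy-3-methoxyphenyl)-3-oxopropanoate | CCOC(=O)CC(=O)c1ccc(O)c(OC)c1 | intermediate
4 | ethyl 3-[4-(tert-butyldimethylsilyloxy)-3-methoxyphenyl]-3-oxopropanoate | CCOC(=O)CC(=O)c1ccc(O[Si](C)(C)C(C)(C)C)c(OC)c1 | intermediate
5 | ethyl bromopyruvate, ethyl 3-bromo-2-oxopropanoate | CCOC(=O)C(=O)CBr | starting material
6 | diethyl (2R)-2-(bromomethyl)-3-[4-(tert-butyldimethylsilyloxy)-3-methoxybenzoyl]-2-hydroxybutanedioate, either C3 epimer, not isolated | CCOC(=O)C(C(=O)c1ccc(O[Si](C)(C)C(C)(C)C)c(OC)c1)[C@](O)(CBr)C(=O)OCC | intermediate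
7 | diethyl (4S)-2-[4-(tert-butyldimethylsilyloxy)-3-methoxyphenyl]-4-hydroxy-4,5-dihydrofuran-3,4-dicarboxylate | CCOC(=O)C1=C(c2ccc(O[Si](C)(C)C(C)(C)C)c(OC)c2)OC[C@]1(O)C(=O)OCC | intermediate
8 | ethyl (4S)-2-[4-(tert-butyldimethylsilyloxy)-3-methoxyphenyl]-4-hydroxy-4-[methoxy(methyl)carbamoyl]-4,5-dihydrofuran-3-carboxylate | CCOC(=O)C1=C(c2ccc(O[Si](C)(C)C(C)(C)C)c(OC)c2)OC[C@]1(O)C(=O)N(C)OC | intermediate
9 | 4-bromo-2-methoxyphenol | COc1cc(Br)ccc1O | starting material
10 | (4-bromo-2-methoxyphenoxy)(tert-butyl)dimethylsilane | COc1cc(Br)ccc1O[Si](C)(C)C(C)(C)C | intermediate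
11 | [4-(tert-butyldimethylsilyloxy)-3-methoxyphenyl]lithium, not isolated | COc1cc([Li])ccc1O[Si](C)(C)C(C)(C)C | intermediate
12 | ethyl (4S)-4-[4-(tert-butyldimethylsilyloxy)-3-methoxybenzoyl]-2-[4-(tert-butyldimethylsilyloxy)-3-methoxyphenyl]-4-hydroxy-4,5-dihydrofuran-3-carboxylate | CCOC(=O)C1=C(c2ccc(O[Si](C)(C)C(C)(C)C)c(OC)c2)OC[C@]1(O)C(=O)c1ccc(O[Si](C)(C)C(C)(C)C)c(OC)c1 | intermediate
13 | ethyl (2R,3R,4S)-4-[4-(tert-butyldimethylsilyloxy)-3-methoxybenzoyl]-2-[4-(tert-butyldimethylsilyloxy)-3-methoxyphenyl]-4-hydroxyoxolane-3-carboxylate; H2, H3 and OH cis | CCOC(=O)[C@@H]1[C@H](c2ccc(O[Si](C)(C)C(C)(C)C)c(OC)c2)OC[C@]1(O)C(=O)c1ccc(O[Si](C)(C)C(C)(C)C)c(OC)c1 | intermediate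
14 | (3S,4R,5R)-5-[4-(tert-butyldimethylsilyloxy)-3-methoxyphenyl]-3-{[4-(tert-butyldimethylsilyloxy)-3-methoxyphenyl](hydroxy)methyl}-4-(hydroxymethyl)oxolan-3-ol, both epimers at the carbinol carbon C7' | OC[C@@H]1[C@H](c2ccc(O[Si](C)(C)C(C)(C)C)c(OC)c2)OC[C@]1(O)C(O)c1ccc(O[Si](C)(C)C(C)(C)C)c(OC)c1 | intermediate
15 | [4-(tert-butyldimethylsilyloxy)-3-methoxyphenyl]{(3S,4R,5R)-5-[4-(tert-butyldimethylsilyloxy)-3-methoxyphenyl]-3-hydroxy-4-(hydroxymethyl)oxolan-3-yl}methanone, not isolated | OC[C@@H]1[C@H](c2ccc(O[Si](C)(C)C(C)(C)C)c(OC)c2)OC[C@]1(O)C(=O)c1ccc(O[Si](C)(C)C(C)(C)C)c(OC)c1 | intermediate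
16 | (3aS,6R,6aR)-3,6-bis[4-(tert-butyldimethylsilyloxy)-3-methoxyphenyl]tetrahydro-1H,3H-furo[3,4-c]furan-3,3a(4H)-diol, hemiketal at C7' (C3), anomeric configuration not defined | COc1cc([C@@H]2OC[C@@]3(O)[C@@H]2COC3(O)c2ccc(O[Si](C)(C)C(C)(C)C)c(OC)c2)ccc1O[Si](C)(C)C(C)(C)C | intermediate
17 | ring B oxocarbenium ion from 16 (C7'=O+, C8' hydroxyl and ring A unchanged), not isolated | COc1cc([C@@H]2OC[C@@]3(O)[C@@H]2C[O+]=C3c2ccc(O[Si](C)(C)C(C)(C)C)c(OC)c2)ccc1O[Si](C)(C)C(C)(C)C | intermediate
18 | (3S,3aS,6R,6aR)-3,6-bis[4-(tert-butyldimethylsilyloxy)-3-methoxyphenyl]tetrahydro-1H,3H-furo[3,4-c]furan-3a(4H)-ol | COc1cc([C@@H]2OC[C@@]3(O)[C@@H]2CO[C@H]3c2ccc(O[Si](C)(C)C(C)(C)C)c(OC)c2)ccc1O[Si](C)(C)C(C)(C)C | intermediate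
19 | (3S,3aS,6R,6aR)-3,6-bis(4-hydroxy-3-methoxyphenyl)tetrahydro-1H,3H-furo[3,4-c]furan-3a(4H)-ol, CNP0138682.2 | COc1cc([C@@H]2OC[C@@]3(O)[C@@H]2CO[C@H]3c2ccc(O)c(OC)c2)ccc1O | target

Total step count: 11. Longest linear sequence: 10 steps (steps 1–4 and 6–11); step 5 is a one-step side branch.

Steps most likely to fail

Step 3. What may go wrong: weak enantiofacial discrimination in the aldol addition of the acyclic, conformationally mobile aroylacetate enolate, made worse if the aldol reverses before ring closure. Fallback: setting out from 4 and 5, the annulation is run with an achiral base (Et3N, THF, 0 °C), which should give the racemic diester F1. The enantiomers are then separated by preparative supercritical-fluid chromatography on an amylose tris(3,5-dimethylphenylcarbamate) phase. The (4R)-enantiomer F2 is set aside and the (4S)-enantiomer is 7, where the route is rejoined.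

Step 7. What may go wrong: the hindered, electron-poor tetrasubstituted alkene fails to turn over on the homogeneous catalyst, or acidic iridium hydride species dehydrate the carbinol to the furan. Fallback: setting out from 7, the alkene is reduced before the second aryl group is attached, by heterogeneous hydrogenation (H2, 50 bar, Rh/Al2O3, EtOAc, rt). The substrate should adsorb through its less hindered hydroxyl face and give the all-cis saturated diester F3. Selective amidation of the α-hydroxy ester (MeNH(OMe)·HCl, i-PrMgCl, THF, −20 °C) should give the saturated Weinreb amide F4. Addition of aryllithium 11 at −78 °C, kept cold because C8 is now enolisable, comes back to the route at 13.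

Step 9. What may go wrong: oxidative cleavage of the C7'–C8' glycol on the manganese dioxide surface competes with oxidation of the benzylic alcohol. Fallback: setting out from 13, the oxidation level is not adjusted at all and C7' is set by chelation-controlled reduction (Zn(BH4)2, Et2O, −20 °C, then LiBH4, THF). Hydride should attack the zinc chelate of the ketone and the C8' hydroxyl from the side of the C9'H2 group and not from the more crowded C8 side, giving the (7'S)-triol F5. Selective sulfonylation of the primary hydroxyl (TsCl, pyridine, 0 °C) gives the C9 monotosylate F6. Treatment with NaH (THF, 0 °C) closes ring B by a 5-exo-tet Williamson etherification with retention at C7', coming back to the route at 18.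

Further compounds
F1 | step 3 | racemic diethyl 2-[4-(tert-butyldimethylsilyloxy)-3-methoxyphenyl]-4-hydroxy-4,5-dihydrofuran-3,4-dicarboxylate | CCOC(=O)C1=C(c2ccc(O[Si](C)(C)C(C)(C)C)c(OC)c2)OCC1(O)C(=O)OCC
F2 | step 3 | diethyl (4R)-2-[4-(tert-butyldimethylsilyloxy)-3-methoxyphenyl]-4-hydroxy-4,5-dihydrofuran-3,4-dicarboxylate | CCOC(=O)C1=C(c2ccc(O[Si](C)(C)C(C)(C)C)c(OC)c2)OC[C@@]1(O)C(=O)OCC
F3 | step 7 | diethyl (2R,3R,4S)-2-[4-(tert-butyldimethylsilyloxy)-3-methoxyphenyl]-4-hydroxyoxolane-3,4-dicarboxylate | CCOC(=O)[C@@H]1[C@H](c2ccc(O[Si](C)(C)C(C)(C)C)c(OC)c2)OC[C@]1(O)C(=O)OCC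
F4 | step 7 | ethyl (2R,3R,4S)-2-[4-(tert-butyldimethylsilyloxy)-3-methoxyphenyl]-4-hydroxy-4-[methoxy(methyl)carbamoyl]oxolane-3-carboxylate | CCOC(=O)[C@@H]1[C@H](c2ccc(O[Si](C)(C)C(C)(C)C)c(OC)c2)OC[C@]1(O)C(=O)N(C)OC
F5 | step 9 | (3S,4R,5R)-5-[4-(tert-butyldimethylsilyloxy)-3-methoxyphenyl]-3-{(S)-[4-(tert-butyldimethylsilyloxy)-3-methoxyphenyl](hydroxy)methyl}-4-(hydroxymethyl)oxolan-3-ol | OC[C@@H]1[C@H](c2ccc(O[Si](C)(C)C(C)(C)C)c(OC)c2)OC[C@]1(O)[C@@H](O)c1ccc(O[Si](C)(C)C(C)(C)C)c(OC)c1
F6 | step 9 | C9 mono-p-toluenesulfonate of F5 (primary hydroxyl sulfonylated, other centres unchanged) | Cc1ccc(S(=O)(=O)OC[C@@H]2[C@H](c3ccc(O[Si](C)(C)C(C)(C)C)c(OC)c3)OC[C@]2(O)[C@@H](O)c2ccc(O[Si](C)(C)C(C)(C)C)c(OC)c2)cc1
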